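The plan rests on one disconnection: ring A is cut at C3–C4 and C5–C10 (labdane numbering), which also opens ring B and leaves the acyclic trienone 12. The key step is an intramolecular Diels–Alder reaction in which a β,β-dimethyl enone (C4=C5–C6=O) adds to a (Z)-configured penta-2,4-dien-2-yl unit (C10=C1–C2=C3). It closes rings A and B and creates the quaternary C10 next to the gem-dimethyl C4 in one operation, and the C9 stereocentre steers the diene face through allylic strain. It exploits the C4/C5/C10 array at the A/B ring fusion. C5 is then epimerised, and the side chain is added by Julia–Kocienski olefination.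

Key step: step 8

Remark: atom labels C1–C20 in the Why lines follow labdane numbering of the target; compound names use systematic numbering unless stated.
Assumption: the enantiomer named for each chiral ligand is the one taken to give the stated configuration; if the sense of induction is opposite, the antipode is used.

Step 1
Reactants: 1 acrolein
Product: 2 1,1-dibromobuta-1,3-diene
Conditions: CBr4, PPh3, Zn, CH2Cl2, 0 °C → rt
Reagents that add atoms: carbon tetrabromide, BrC(Br)(Br)Br
Why: Wittig-type dibromomethylenation of the aldehyde by Ph3P=CBr2 made in situ (first stage of the Corey–Fuchs sequence) is general for enals and installs the carbon that becomes C10.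

Step 2
Reactants: 2 1,1-dibromobuta-1,3-diene
Product: 3 (3Z)-4-bromopenta-1,3-diene (Br cis to the vinyl group)
Conditions: MeZnCl, PdCl2(DPEphos) (cat.), THF, 0 °C
Reagents that add atoms: methylzinc chloride, C[Zn]Cl
Why: In the Negishi coupling of a 1,1-dibromoalkene, oxidative addition occurs first at the C–Br bond trans to the alkenyl substituent, so the methyl enters trans to the vinyl group and the remaining bromide, cis to it, fixes the diene geometry.

Step 3
Reactants: 3 (3Z)-4-bromopenta-1,3-diene
Product: 4 4,4,5,5-tetramethyl-2-[(2E)-penta-2,4-dien-2-yl]-1,3,2-dioxaborolane (boron cis to the vinyl group)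
Conditions: B2pin2, PdCl2(PPh3)2 (cat.), PPh3, KOPh, PhMe, 50 °C
Reagents that add atoms: bis(pinacolato)diboron, CC1(C)OB(OC1(C)C)B1OC(C)(C)C(C)(C)O1
Why: Miyaura borylation of an alkenyl bromide proceeds with retention of alkene geometry and gives a boronate suited to rhodium-catalysed addition.

Step 4
Reactants: 5 (benzyloxy)acetaldehyde; 6 methyl 2-(triphenylphosphoranylidene)acetate
Product: 7 methyl (2E)-4-(benzyloxy)but-2-enoate
Conditions: CH2Cl2, rt
Reagents that add atoms: none
Why: Wittig olefination with a stabilised ylide gives the (E)-enoate selectively.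

Step 5
Reactants: 4 dienyl boronate; 7 methyl (2E)-4-(benzyloxy)but-2-enoate
Product: 8 methyl (3R,4Z)-3-[(benzyloxy)methyl]-4-methylhepta-4,6-dienoate
Conditions: [Rh(OH)((S)-binap)]2 (cat.), KOH (cat.), dioxane/H2O, 40 °C
Reagents that add atoms: none
Why: Rhodium-catalysed asymmetric 1,4-addition of an alkenylboronate to an (E)-enoate (Hayashi–Miyaura reaction) forms C9–C10 with retention of the alkenyl geometry, and the BINAP-bound alkenylrhodium species selects one enoate face, which sets C9.

Step 6
Reactants: 8 dienoate; 9 2-bromo-N-methoxy-N-methylacetamide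
Product: 10 methyl (3R,4Z)-3-[(benzyloxy)methyl]-2-{2-[methoxy(methyl)amino]-2-oxoethyl}-4-methylhepta-4,6-dienoate (C2 epimers)
Conditions: LiN(iPr)2, THF, −78 °C; then 9, −78 → −20 °C
Reagents that add atoms: none
Why: SN2 alkylation of the lithium ester enolate brings in C7 and C6; the new centre C8 forms without reliable control, which does not matter because it is equilibrated in step 8 and becomes sp2 in step 15.

Step 7
Reactants: 10 Weinreb amide ester; 11 (2-methylprop-1-en-1-yl)magnesium bromide
Product: 12 methyl (3R,4Z)-3-[(benzyloxy)methyl]-4-methyl-2-(4-methyl-2-oxopent-3-en-1-yl)hepta-4,6-dienoate (C2 epimers)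
Conditions: THF, −40 → 0 °C; aq. NH4Cl
Reagents that add atoms: none
Why: Weinreb ketone synthesis: the alkenyl Grignard reagent adds once to the N-methoxy-N-methylamide through a stable chelated intermediate, faster than to the hindered α-branched methyl ester, and gives the β,β-dimethyl enone.

Step 8
Reactants: 12 trienone
Product: 14 methyl (1R,2S,4aR,8aS)-1-[(benzyloxy)methyl]-5,5,8a-trimethyl-4-oxo-1,2,3,4,4a,5,6,8a-octahydronaphthalene-2-carboxylate (trans-fused), via cis-fused cycloadduct 13 (not isolated)
Conditions: Me2AlCl (2.5 equiv), CH2Cl2, −78 → 0 °C; aq. HCl; then NaOMe (cat.), MeOH, rt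
Reagents that add atoms: none
Why: Complexation of the C6 ketone by Me2AlCl lowers the enone LUMO so that the tethered diene adds in a concerted, asynchronous [4+2] cycloaddition in which C3–C4 bonding (to the gem-dimethyl carbon) runs ahead of C5–C10 bonding (to the methyl-bearing diene terminus); the closest known reaction type is the intramolecular Diels–Alder reaction of 1,7,9-decatrien-3-ones, including its (Z)-diene variant that gives only cis-fused octalones. Ring A is closed as the new cyclohexene by the cycloaddition itself, and ring B by the four-atom tether C6–C9 once C5–C10 forms (type 1 closure through a chair-like tether). The quaternary C10 is controlled by C9: because C9 is cis to C2 on the diene, allylic 1,3-strain holds H9 in the diene plane, with the chain to the dienophile on one face and the CH2OBn group on the other, so the dienophile adds to one face only and C11 ends cis to the C10 methyl. The (Z)-diene can reach the dienophile only with C6 exo, so the kinetic adduct 13 is cis-fused at C5; C5 is alpha to the ketone and is inverted by NaOMe to the trans-decalone, which relieves the axial quaternary C4 on ring B, and the same base sets the C8 ester equatorial. The step needs diene-face selectivity and suppression of a 1,5-hydrogen shift in the (Z)-diene; the first is secured by the 1,3-strain element and the second by Lewis acid activation below room temperature.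

Step 9
Reactants: 14 trans-fused octalone
Product: 15 methyl (1R,2S,4aR,8aS)-1-(hydroxymethyl)-5,5,8a-trimethyl-4-oxodecahydronaphthalene-2-carboxylate
Conditions: H2 (1 atm), Pd/C, EtOAc, rt
Reagents that add atoms: none
Why: Heterogeneous hydrogenation saturates the cis-disubstituted C1=C2 bond and hydrogenolyses the benzyl ether in the same operation, while the hindered ketone and the ester are untouched.

Step 10
Reactants: 15 hydroxy keto ester
Product: 16 methyl (1R,2S,4aR,8aS)-1-formyl-5,5,8a-trimethyl-4-oxodecahydronaphthalene-2-carboxylate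
Conditions: Dess–Martin periodinane, CH2Cl2, 0 °C → rt (15 used directly after step 9)
Reagents that add atoms: none
Why: Dess–Martin oxidation gives the aldehyde under neutral, non-enolising conditions, so C9 alpha to the new carbonyl is not epimerised.

Step 11
Reactants: 17 rac-2-ethenyl-2-methyloxirane; 18 4-methoxybenzyl alcohol
Product: 19 (2S)-2-[(4-methoxyphenyl)methoxy]-2-methylbut-3-en-1-ol
Conditions: Pd2(dba)3·CHCl3 (cat.), (R,R)-N,N'-(cyclohexane-1,2-diyl)bis[2-(diphenylphosphino)benzamide] (cat.), BEt3 (cat.), CH2Cl2, rt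
Reagents that add atoms: none
Why: Palladium-catalysed dynamic kinetic asymmetric allylic etherification (Tsuji–Trost type) of the racemic vinyl epoxide: the π-allyl intermediates interconvert, the borane delivers the alcohol to the tertiary terminus, and the chiral diphosphine sets the tertiary ether carbon (the future C13).

Step 12
Reactants: 19 alcohol; 20 1-phenyl-1H-tetrazole-5-thiol
Product: 21 5-{[(2S)-2-[(4-methoxyphenyl)methoxy]-2-methylbut-3-en-1-yl]sulfanyl}-1-phenyl-1H-tetrazole
Conditions: PPh3, DIAD, THF, 0 °C → rt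
Reagents that add atoms: none
Why: Mitsunobu thioetherification of the primary alcohol with the acidic tetrazolethiol; the stereocentre is not involved.

Step 13
Reactants: 21 sulfide
Product: 22 5-{[(2S)-2-[(4-methoxyphenyl)methoxy]-2-methylbut-3-en-1-yl]sulfonyl}-1-phenyl-1H-tetrazole
Conditions: (NH4)6Mo7O24·4H2O (cat.), H2O2 (30% aq.), EtOH, 0 °C → rt
Reagents that add atoms: hydrogen peroxide, OO
Why: Molybdate-catalysed peroxide oxidation takes the sulfide to the sulfone and leaves the isolated vinyl group and the PMB ether intact.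

Step 14
Reactants: 16 keto aldehyde; 22 sulfone
Product: 23 methyl (5R,8S,9R,10S,11E,13S)-13-[(4-methoxybenzyl)oxy]-6-oxolabda-11,14-dien-17-oate (labdane numbering)
Conditions: KN(SiMe3)2, DME, −78 °C; add 16; −78 °C → rt
Reagents that add atoms: none
Why: Julia–Kocienski olefination: the metalated phenyltetrazolyl sulfone adds to the aldehyde, and Smiles rearrangement with loss of SO2 and tetrazolate gives the (E)-alkene preferentially with α-branched aldehydes; C13 comes from 22, and C9 is retained because addition at −78 °C outpaces enolisation.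

Step 15
Reactants: 23 keto ester
Product: 26 methyl (5R,9S,10S,11E,13S)-13-[(4-methoxybenzyl)oxy]-6-oxolabda-7,11,14-trien-17-oate, via α-phenylselanyl ketone 24 (not isolated), via selenoxide 25 (not isolated)
Conditions: LiN(iPr)2, THF, −78 °C; PhSeBr; then H2O2 (30% aq.), pyridine, CH2Cl2, 0 °C → rt
Reagents that add atoms: none
Why: Kinetic deprotonation of the ketone at C7 (C5 is a hindered methine), α-selenenylation and selenoxide syn-elimination (only C8 carries a β-hydrogen) introduce the C7=C8 double bond, and C8 stops being a stereocentre.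

Step 16
Reactants: 26 enone ester
Product: 27 (5R,6S,9S,10S,11E,13S)-13-[(4-methoxybenzyl)oxy]labda-7,11,14-triene-6,17-diol
Conditions: iBu2AlH (excess), CH2Cl2, −78 → 0 °C; aq. potassium sodium tartrate (KNaC4H4O6)
Reagents that add atoms: none
Why: iBu2AlH effects 1,2-reduction of the enone and reduces the enoate to the allylic alcohol; hydride attacks C6 from the face opposite the axial C10 and C4 methyl groups, giving the axial 6-alcohol cis to the C10 methyl (6S).

Step 17
Reactants: 27 diol
Product: 28 (5R,6S,9S,10S,11E,13S)-13-[(4-methoxybenzyl)oxy]labda-7,11,14-triene-6,17-diyl diacetate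
Conditions: Ac2O, DMAP (cat.), pyridine, rt
Reagents that add atoms: acetic anhydride, CC(=O)OC(C)=O
Why: DMAP-catalysed acetylation esterifies the primary allylic and the hindered secondary allylic alcohol; the tertiary oxygen is masked as its PMB ether, so no chemoselectivity is required.

Step 18
Reactants: 28 diacetate PMB ether
Product: 29 (5R,6S,9S,10S,11E,13S)-13-hydroxylabda-7,11,14-triene-6,17-diyl diacetate (target, CNP0103498.1)
Conditions: DDQ, CH2Cl2/pH 7 phosphate buffer, 0 °C
Reagents that add atoms: none
Why: Oxidative cleavage of the p-methoxybenzyl ether by DDQ (hydride abstraction, then hydrolysis of the oxocarbenium ion) under buffered conditions frees the tertiary bis-allylic alcohol without ionising it or touching the acetates.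

Compound list
1 | acrolein (prop-2-enal) | C=CC=O | starting material
2 | 1,1-dibromobuta-1,3-diene | C=CC=C(Br)Br | intermediate
3 | (3Z)-4-bromopenta-1,3-diene | C=C/C=C(/C)Br | intermediate
4 | 4,4,5,5-tetramethyl-2-[(2E)-penta-2,4-dien-2-yl]-1,3,2-dioxaborolane | C=C/C=C(/C)B1OC(C)(C)C(C)(C)O1 | intermediate
5 | (benzyloxy)acetaldehyde | O=CCOCc1ccccc1 | starting material
6 | methyl 2-(triphenylphosphoranylidene)acetate | COC(=O)C=P(c1ccccc1)(c1ccccc1)c1ccccc1 | starting material
7 | methyl (2E)-4-(benzyloxy)but-2-enoate | COC(=O)/C=C/COCc1ccccc1 | intermediate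
8 | methyl (3R,4Z)-3-[(benzyloxy)methyl]-4-methylhepta-4,6-dienoate | COC(=O)C[C@@H](COCc1ccccc1)/C(C)=C\C=C | intermediate
9 | 2-bromo-N-methoxy-N-methylacetamide | CON(C)C(=O)CBr | starting material
10 | methyl (3R,4Z)-3-[(benzyloxy)methyl]-2-{2-[methoxy(methyl)amino]-2-oxoethyl}-4-methylhepta-4,6-dienoate (C2 epimers) | COC(=O)C(CC(=O)N(C)OC)[C@@H](COCc1ccccc1)/C(C)=C\C=C | intermediate
11 | (2-methylprop-1-en-1-yl)magnesium bromide | CC(C)=C[Mg]Br | starting material
12 | methyl (3R,4Z)-3-[(benzyloxy)methyl]-4-methyl-2-(4-methyl-2-oxopent-3-en-1-yl)hepta-4,6-dienoate (C2 epimers) | COC(=O)C(CC(=O)C=C(C)C)[C@@H](COCc1ccccc1)/C(C)=C\C=C | intermediate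
13 | methyl (1R,4aS,8aS)-1-[(benzyloxy)methyl]-5,5,8a-trimethyl-4-oxo-1,2,3,4,4a,5,6,8a-octahydronaphthalene-2-carboxylate (cis-fused, C2 epimers) | c1ccccc1COC[C@@H]1C(C(=O)OC)CC(=O)[C@H]2C(C)(C)CC=C[C@@]12C | intermediate
14 | methyl (1R,2S,4aR,8aS)-1-[(benzyloxy)methyl]-5,5,8a-trimethyl-4-oxo-1,2,3,4,4a,5,6,8a-octahydronaphthalene-2-carboxylate (trans-fused) | c1ccccc1COC[C@@H]1[C@@H](C(=O)OC)CC(=O)[C@@H]2C(C)(C)CC=C[C@@]12C | intermediate
15 | methyl (1R,2S,4aR,8aS)-1-(hydroxymethyl)-5,5,8a-trimethyl-4-oxodecahydronaphthalene-2-carboxylate | OC[C@@H]1[C@@H](C(=O)OC)CC(=O)[C@@H]2C(C)(C)CCC[C@@]12C | intermediate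
16 | methyl (1R,2S,4aR,8aS)-1-formyl-5,5,8a-trimethyl-4-oxodecahydronaphthalene-2-carboxylate | O=C[C@@H]1[C@@H](C(=O)OC)CC(=O)[C@@H]2C(C)(C)CCC[C@@]12C | intermediate
17 | rac-2-ethenyl-2-methyloxirane | C=CC1(C)CO1 | starting material
18 | 4-methoxybenzyl alcohol | COc1ccc(CO)cc1 | starting material
19 | (2S)-2-[(4-methoxyphenyl)methoxy]-2-methylbut-3-en-1-ol | C=C[C@](C)(OCc1ccc(OC)cc1)CO | intermediate
20 | 1-phenyl-1H-tetrazole-5-thiol | Sc1nnnn1-c1ccccc1 | starting material
21 | 5-{[(2S)-2-[(4-methoxyphenyl)methoxy]-2-methylbut-3-en-1-yl]sulfanyl}-1-phenyl-1H-tetrazole | C=C[C@](C)(OCc1ccc(OC)cc1)CSc1nnnn1-c1ccccc1 | intermediate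
22 | 5-{[(2S)-2-[(4-methoxyphenyl)methoxy]-2-methylbut-3-en-1-yl]sulfonyl}-1-phenyl-1H-tetrazole | C=C[C@](C)(OCc1ccc(OC)cc1)CS(=O)(=O)c1nnnn1-c1ccccc1 | intermediate
23 | methyl (5R,8S,9R,10S,11E,13S)-13-[(4-methoxybenzyl)oxy]-6-oxolabda-11,14-dien-17-oate | C=C[C@](C)(OCc1ccc(OC)cc1)/C=C/[C@@H]1[C@@H](C(=O)OC)CC(=O)[C@@H]2C(C)(C)CCC[C@@]12C | intermediate
24 | 7-(phenylselanyl) derivative of 23 (C7 epimers) | C=C[C@](C)(OCc1ccc(OC)cc1)/C=C/[C@@H]1[C@@H](C(=O)OC)C([Se]c3ccccc3)C(=O)[C@@H]2C(C)(C)CCC[C@@]12C | intermediate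
25 | selenoxide of 24 | C=C[C@](C)(OCc1ccc(OC)cc1)/C=C/[C@@H]1[C@@H](C(=O)OC)C([Se](=O)c3ccccc3)C(=O)[C@@H]2C(C)(C)CCC[C@@]12C | intermediate
26 | methyl (5R,9S,10S,11E,13S)-13-[(4-methoxybenzyl)oxy]-6-oxolabda-7,11,14-trien-17-oate | C=C[C@](C)(OCc1ccc(OC)cc1)/C=C/[C@@H]1C(C(=O)OC)=CC(=O)[C@@H]2C(C)(C)CCC[C@@]12C | intermediate
27 | (5R,6S,9S,10S,11E,13S)-13-[(4-methoxybenzyl)oxy]labda-7,11,14-triene-6,17-diol | C=C[C@](C)(OCc1ccc(OC)cc1)/C=C/[C@@H]1C(CO)=C[C@H](O)[C@@H]2C(C)(C)CCC[C@@]12C | intermediate
28 | (5R,6S,9S,10S,11E,13S)-13-[(4-methoxybenzyl)oxy]labda-7,11,14-triene-6,17-diyl diacetate | C=C[C@](C)(OCc1ccc(OC)cc1)/C=C/[C@@H]1C(COC(C)=O)=C[C@H](OC(C)=O)[C@@H]2C(C)(C)CCC[C@@]12C | intermediate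
29 | (5R,6S,9S,10S,11E,13S)-13-hydroxylabda-7,11,14-triene-6,17-diyl diacetate | C=C[C@](C)(O)/C=C/[C@@H]1C(COC(C)=O)=C[C@H](OC(C)=O)[C@@H]2C(C)(C)CCC[C@@]12C | target

Total step count: 18. Longest linear sequence: 14 steps (steps 1–3, 5–10 and 14–18, from acrolein).

Steps most likely to fail

Step 8 (key step). Both new bonds end at fully substituted carbons, so the cycloaddition may stall. The (Z)-diene may also isomerise, undergo a 1,5-hydrogen shift or polymerise under the Lewis acid before it cyclises. The fallback sets out from 12 and comes back at 14. The enone is converted with 1,2-bis(trimethylsilyloxy)ethane and catalytic Me3SiOTf at −78 °C into the 2-alkenyl-1,3-dioxolane F1. Catalytic triflic acid then opens F1 to a dioxolanylium (oxy-allyl) cation, which adds to the diene in a stepwise ionic Diels–Alder reaction and gives the ketal cycloadduct F2. Aqueous HCl hydrolysis of F2 and the NaOMe equilibration of step 8 then give 14.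

Step 5. Transmetalation of the hindered, α-methyl dienylboronate may be slow, so that protodeboronation or rhodium migration along the diene erodes yield and alkene geometry; face selection at the enoate may also be poor. The fallback sets out from 3 and 7 and comes back at 8. Ester 7 is saponified (LiOH) to (2E)-4-(benzyloxy)but-2-enoic acid F3. F3 is activated with pivaloyl chloride/Et3N and coupled with lithiated 4-phenyl-1,3-oxazolidin-2-one (whichever enantiomer leads to 8) to give the N-enoyl imide F4. The dienylmagnesium bromide made from 3 (Mg, THF) adds in the presence of CuBr·SMe2, anti to the phenyl group of the auxiliary, to give the conjugate adduct F5. NaOMe/MeOH cleaves the auxiliary from F5 and returns 8.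

Step 14. The metalated β-alkoxy sulfone may expel the PMB-oxide, or deprotonate the hindered α-branched aldehyde (epimerising C9) faster than it adds to the carbonyl. The fallback reverses the polarity; it sets out from 15 and 19 and comes back at 23. Mitsunobu reaction of 15 with 20 gives the decalinylmethyl sulfide F6, and molybdate/H2O2 oxidation gives the sulfone F7. Alcohol 19 is oxidised with Dess–Martin periodinane to the non-enolisable aldehyde F8. Metalation of F7 with KN(SiMe3)2 and addition of F8 gives 23 by Julia–Kocienski olefination.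

Further compounds
F1 | step 8 | methyl (3R,4Z)-3-[(benzyloxy)methyl]-4-methyl-2-{[2-(2-methylprop-1-en-1-yl)-1,3-dioxolan-2-yl]methyl}hepta-4,6-dienoate (C2 epimers) | COC(=O)C(CC1(C=C(C)C)OCCO1)[C@@H](COCc1ccccc1)/C(C)=C\C=C
F2 | step 8 | ethylene ketal of cis-fused cycloadduct 13 (C2 epimers) | c1ccccc1COC[C@@H]1C(C(=O)OC)CC3(OCCO3)[C@H]2C(C)(C)CC=C[C@@]12C
F3 | step 5 | (2E)-4-(benzyloxy)but-2-enoic acid | OC(=O)/C=C/COCc1ccccc1
F4 | step 5 | 3-[(2E)-4-(benzyloxy)but-2-enoyl]-4-phenyl-1,3-oxazolidin-2-one (one enantiomer; the auxiliary is drawn without its configuration here and in F5) | O=C(/C=C/COCc1ccccc1)N1C(=O)OCC1c1ccccc1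
F5 | step 5 | 3-{(3R,4Z)-3-[(benzyloxy)methyl]-4-methylhepta-4,6-dienoyl}-4-phenyl-1,3-oxazolidin-2-one | O=C(C[C@@H](COCc1ccccc1)/C(C)=C\C=C)N1C(=O)OCC1c1ccccc1
F6 | step 14 | methyl (1R,2S,4aR,8aR)-5,5,8a-trimethyl-4-oxo-1-{[(1-phenyl-1H-tetrazol-5-yl)sulfanyl]methyl}decahydronaphthalene-2-carboxylate | c1ccccc1-n1nnnc1SC[C@@H]1[C@@H](C(=O)OC)CC(=O)[C@@H]2C(C)(C)CCC[C@@]12C
F7 | step 14 | methyl (1R,2S,4aR,8aR)-5,5,8a-trimethyl-4-oxo-1-{[(1-phenyl-1H-tetrazol-5-yl)sulfonyl]methyl}decahydronaphthalene-2-carboxylate | c1ccccc1-n1nnnc1S(=O)(=O)C[C@@H]1[C@@H](C(=O)OC)CC(=O)[C@@H]2C(C)(C)CCC[C@@]12C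
F8 | step 14 | (2S)-2-[(4-methoxyphenyl)methoxy]-2-methylbut-3-enal | C=C[C@](C)(OCc1ccc(OC)cc1)C=O
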